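**Plan**
- Retrosynthesis: remove the three MOM ethers; take H from C2/C3 (flavanone ← flavone 19); contract ring C by one carbon by re-forming the C2–C4 bond, so that C3 becomes the CH2 of a cyclopropanol fused on a dihydrobenzofuran (18); cut C2–C4 (acyl transfer) and O1–CH2 (ether) to salicylamide 9 and benzylic alcohol 15.
- Forward: ring A is resorcinol and ring B with its pyran ring is a bought chromanone; the furanone ring is closed by anionic acyl transfer, the cyclopropane by methylene transfer, and ring C arises last by one-carbon ring expansion; reduction and deprotection follow.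
- Enabling feature: C2 carries both the ring oxygen O1 and the electron-rich aryl of ring B, and C4 carries oxygen; an O-centred radical at C4 of 18 therefore breaks the C2–C4 bond shared by the three- and five-membered rings, and the resulting C2 radical is easily oxidized to the C2=C3 double bond.
- Regiochemistry: prenyl sits between two oxygens of a mirror-symmetric arene and O1 is introduced para to it, so both ortho positions for the acyl carbon are equivalent and only the 6-prenyl pattern can form.
- Stereochemistry: the single stereocentre C2 (S) comes from ligand-controlled copper hydride conjugate reduction of flavone 19.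

Key step: step 12

Assumption: the sense of induction of the copper hydride catalyst in step 13 is assigned beforehand on a model flavone; the ligand is written as (S)-DTBM-SEGPHOS and its mirror image is taken if the model points the other way.

Step 1
Reactants: 1 resorcinol
Product: 2 1,3-bis(methoxymethoxy)benzene
Conditions: NaH, MOMCl, DMF, 0 °C to rt
Reagents that add atoms: chloromethyl methyl ether, COCCl
Why: Williamson-type double O-alkylation of the bis-phenoxide gives the bis-acetal whose two OMOM groups later direct metalation to the carbon between them.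

Step 2
Reactants: 2 1,3-bis(methoxymethoxy)benzene
Product: 4 1,3-bis(methoxymethoxy)-2-(3-methylbut-2-en-1-yl)benzene, via 2-lithio-1,3-bis(methoxymethoxy)benzene 3 (not isolated)
Conditions: n-BuLi, THF, 0 °C; then CuBr·SMe2 (10 mol %), prenyl bromide, −78 °C to rt
Reagents that add atoms: 1-bromo-3-methylbut-2-ene (prenyl bromide), CC(C)=CCBr
Why: Directed ortho-metalation at the doubly activated position between the two OMOM groups, then copper-mediated SN2 alkylation, should place the prenyl group on the future C6 with both neighbouring oxygens already present.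

Step 3
Reactants: 4 1,3-bis(methoxymethoxy)-2-(3-methylbut-2-en-1-yl)benzene
Product: 6 3,5-bis(methoxymethoxy)-4-(3-methylbut-2-en-1-yl)phenol, via aryl pinacol boronate 5 (not isolated)
Conditions: [Ir(OMe)(cod)]2 (1.5 mol %), dtbpy (3 mol %), B2pin2 (0.6 equiv), THF, 80 °C; then NaOH, H2O2, THF/H2O, 0 °C
Reagents that add atoms: bis(pinacolato)diboron, CC1(C)OB(OC1(C)C)B1OC(C)(C)C(C)(C)O1 (boron of 5); hydrogen peroxide, OO (phenol oxygen of 6)
Why: Sterically governed iridium-catalysed C–H borylation should take the only ring C–H without an ortho substituent (para to prenyl), and C–B oxidation then gives a phenol whose two ortho positions are equivalent, so that the later acylation cannot lead to the 8-prenyl isomer.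

Step 4
Reactants: 6 3,5-bis(methoxymethoxy)-4-(3-methylbut-2-en-1-yl)phenol
Product: 7 3,5-bis(methoxymethoxy)-4-(3-methylbut-2-en-1-yl)phenyl N,N-diethylcarbamate
Conditions: NaH, ClC(O)NEt2, THF, 0 °C to rt
Reagents that add atoms: N,N-diethylcarbamoyl chloride, CCN(CC)C(Cl)=O
Why: O-Acylation of the phenoxide installs the group that directs ortho-lithiation and carries the future C4 carbonyl carbon.

Step 5
Reactants: 7 3,5-bis(methoxymethoxy)-4-(3-methylbut-2-en-1-yl)phenyl N,N-diethylcarbamate
Product: 9 N,N-diethyl-6-hydroxy-2,4-bis(methoxymethoxy)-3-(3-methylbut-2-en-1-yl)benzamide, via ortho-lithiated carbamate 8 (not isolated)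
Conditions: LiN(iPr)2, THF, −78 °C to rt; then AcOH
Reagents that add atoms: none
Why: Anionic ortho-Fries rearrangement, in which lithiation between the carbamate and an OMOM group (both ortho sites are equivalent) and a 1,3-shift of the carbamoyl group from O to C should give the salicylamide with O1 free and the C4–C4a bond made.

Step 6
Reactants: 10 7-hydroxy-2,2-dimethylchroman-4-one
Product: 12 2,2-dimethyl-2H-chromen-7-ol, via 2,2-dimethylchromane-4,7-diol 11 (not isolated)
Conditions: NaBH4, MeOH, 0 °C; then p-TsOH·H2O (cat.), toluene, 60 °C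
Reagents that add atoms: none
Why: Hydride reduction of the aryl ketone and acid-catalysed dehydration of the benzylic alcohol (para to the phenol) should give the 2,2-dimethylchromene with the linear ring fusion fixed by the bought chromanone.

Step 7
Reactants: 12 2,2-dimethyl-2H-chromen-7-ol
Product: 13 7-hydroxy-2,2-dimethyl-2H-chromene-6-carbaldehyde
Conditions: MgCl2, Et3N, (CH2O)n, MeCN, reflux
Reagents that add atoms: formaldehyde (as paraformaldehyde), C=O
Why: Magnesium phenoxide-directed ortho-formylation (hydroxymethylation, then hydride transfer to a second formaldehyde) should go to the less hindered ortho position C6 and not to C8 between the two ring oxygens.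

Step 8
Reactants: 13 7-hydroxy-2,2-dimethyl-2H-chromene-6-carbaldehyde
Product: 14 7-(methoxymethoxy)-2,2-dimethyl-2H-chromene-6-carbaldehyde
Conditions: NaH, MOMCl, DMF, 0 °C to rt
Reagents that add atoms: chloromethyl methyl ether, COCCl
Why: O-Alkylation of the chelated phenoxide protects the future 2'-hydroxyl as a MOM ether, so that all three phenols are released in one final operation.

Step 9
Reactants: 14 7-(methoxymethoxy)-2,2-dimethyl-2H-chromene-6-carbaldehyde
Product: 15 [7-(methoxymethoxy)-2,2-dimethyl-2H-chromen-6-yl]methanol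
Conditions: NaBH4, MeOH, 0 °C
Reagents that add atoms: none
Why: Chemoselective borohydride reduction of the aldehyde should give the benzylic alcohol without touching the chromene double bond.

Step 10
Reactants: 9 N,N-diethyl-6-hydroxy-2,4-bis(methoxymethoxy)-3-(3-methylbut-2-en-1-yl)benzamide; 15 [7-(methoxymethoxy)-2,2-dimethyl-2H-chromen-6-yl]methanol
Product: 16 N,N-diethyl-2,4-bis(methoxymethoxy)-6-{[7-(methoxymethoxy)-2,2-dimethyl-2H-chromen-6-yl]methoxy}-3-(3-methylbut-2-en-1-yl)benzamide
Conditions: PPh3, DIAD, THF, 0 °C to rt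
Reagents that add atoms: none
Why: Mitsunobu etherification joins the acidic, hydrogen-bonded phenol of 9 with the activated benzylic alcohol under neutral conditions and so forms the O1–C2 bond without a labile electron-rich benzylic halide.

Step 11
Reactants: 16 N,N-diethyl-2,4-bis(methoxymethoxy)-6-{[7-(methoxymethoxy)-2,2-dimethyl-2H-chromen-6-yl]methoxy}-3-(3-methylbut-2-en-1-yl)benzamide
Product: 18 4,6-bis(methoxymethoxy)-1a-[7-(methoxymethoxy)-2,2-dimethyl-2H-chromen-6-yl]-5-(3-methylbut-2-en-1-yl)-1,1a-dihydro-6bH-cyclopropa[b][1]benzofuran-6b-ol (racemic; cis-fused), via lithium benzofuran-3-olate 17 (not isolated)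
Conditions: LiN(iPr)2 (1.2 equiv), THF, −78 to 0 °C; then Sm, CH2I2, THF, −78 °C to rt; pH 7 phosphate buffer
Reagents that add atoms: diiodomethane, ICI
Why: Amide-assisted deprotonation of the benzylic OCH2 group and 5-exo-trig acyl transfer with loss of diethylamide should close the furanone ring as the aromatic enolate 17 (C2–C4 bond), and the samarium carbenoid ICH2SmI, which methylenates double bonds bound to a metal alkoxide but leaves isolated alkenes alone, then adds CH2 across C2=C3 of this enolate (cis fusion is the only one possible).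

Step 12
Reactants: 18 4,6-bis(methoxymethoxy)-1a-[7-(methoxymethoxy)-2,2-dimethyl-2H-chromen-6-yl]-5-(3-methylbut-2-en-1-yl)-1,1a-dihydro-6bH-cyclopropa[b][1]benzofuran-6b-ol
Product: 19 5,7-bis(methoxymethoxy)-2-[7-(methoxymethoxy)-2,2-dimethyl-2H-chromen-6-yl]-6-(3-methylbut-2-en-1-yl)-4H-chromen-4-one
Conditions: Mn(acac)3 (2.2 equiv), Cu(OAc)2 (20 mol %), MeCN, 0 °C to rt, Ar
Reagents that add atoms: none
Why: Ligand exchange should give a trivalent manganese cyclopropanolate whose homolysis forms an alkoxy radical at the carbinol carbon; β-scission of the bond shared by the three- and five-membered rings then turns the furan ring (O, C1a, C6b, C6a, C2a) into the six-membered pyranone ring, with the former cyclopropane CH2 as C3 and a radical at C2. This radical is tertiary, benzylic to ring B and α to O1, so divalent copper (re-oxidized by manganese) oxidizes it and loss of a proton from C3 gives the flavone. The closest known reaction type is the oxidative one-carbon ring enlargement of fused cyclopropanols and siloxycyclopropanes to cycloalkenones with FeCl3 or trivalent manganese salts. No ring bond is formed, since the six-membered ring arises by bond cleavage and not by cyclization, and no stereocentre is created because C2 becomes trigonal, so both enantiomers of 18 converge on one achiral product. The step needs scission of the internal and not the external cyclopropane bond, which the stabilization of the C2 radical by O1 and the aryl group secures, and it needs chemoselectivity over the prenyl and chromene alkenes and the electron-rich arenes, which the inner-sphere oxidation of the O–H group by the mild oxidant Mn(acac)3 secures.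

Step 13
Reactants: 19 5,7-bis(methoxymethoxy)-2-[7-(methoxymethoxy)-2,2-dimethyl-2H-chromen-6-yl]-6-(3-methylbut-2-en-1-yl)-4H-chromen-4-one
Product: 20 (2S)-5,7-bis(methoxymethoxy)-2-[7-(methoxymethoxy)-2,2-dimethyl-2H-chromen-6-yl]-6-(3-methylbut-2-en-1-yl)-2,3-dihydro-4H-chromen-4-one
Conditions: Cu(OAc)2·H2O (5 mol %), (S)-DTBM-SEGPHOS (5.5 mol %), (EtO)2MeSiH, t-BuOH, toluene, 0 °C; then aq. NH4F
Reagents that add atoms: none
Why: Conjugate reduction of the chromone by a chiral bisphosphine-ligated monovalent copper hydride (the asymmetric 1,4-reduction known for β,β-disubstituted enones and chromones) should deliver hydride to one face of C2 under ligand control to set the (S) centre, the copper enolate being protonated by t-BuOH before ring C can open, while the prenyl and chromene alkenes are not activated towards hydrocupration.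

Step 14
Reactants: 20 (2S)-5,7-bis(methoxymethoxy)-2-[7-(methoxymethoxy)-2,2-dimethyl-2H-chromen-6-yl]-6-(3-methylbut-2-en-1-yl)-2,3-dihydro-4H-chromen-4-one
Product: 21 target
Conditions: HCl (1.25 M in MeOH), THF, 0 °C to rt
Reagents that add atoms: none
Why: Acid-catalysed acetal exchange with methanol should remove the three MOM groups under conditions in which the flavanone stereocentre is stable (its racemization runs through base-induced ring opening) and which are too mild to cyclize the prenyl group onto the neighbouring phenols.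

**Compound list**
1 | resorcinol | Oc1cccc(O)c1 | starting material
2 | 1,3-bis(methoxymethoxy)benzene | COCOc1cccc(OCOC)c1 | intermediate
3 | 2-lithio-1,3-bis(methoxymethoxy)benzene (formed in the flask) | [Li]c1c(OCOC)cccc1OCOC | intermediate
4 | 1,3-bis(methoxymethoxy)-2-(3-methylbut-2-en-1-yl)benzene | COCOc1cccc(OCOC)c1CC=C(C)C | intermediate
5 | 2-[3,5-bis(methoxymethoxy)-4-(3-methylbut-2-en-1-yl)phenyl]-4,4,5,5-tetramethyl-1,3,2-dioxaborolane (formed in the flask) | COCOc1cc(B2OC(C)(C)C(C)(C)O2)cc(OCOC)c1CC=C(C)C | intermediate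
6 | 3,5-bis(methoxymethoxy)-4-(3-methylbut-2-en-1-yl)phenol | COCOc1cc(O)cc(OCOC)c1CC=C(C)C | intermediate
7 | 3,5-bis(methoxymethoxy)-4-(3-methylbut-2-en-1-yl)phenyl N,N-diethylcarbamate | CCN(CC)C(=O)Oc1cc(OCOC)c(CC=C(C)C)c(OCOC)c1 | intermediate
8 | 2-lithio-3,5-bis(methoxymethoxy)-4-(3-methylbut-2-en-1-yl)phenyl N,N-diethylcarbamate (formed in the flask) | CCN(CC)C(=O)Oc1cc(OCOC)c(CC=C(C)C)c(OCOC)c1[Li] | intermediate
9 | N,N-diethyl-6-hydroxy-2,4-bis(methoxymethoxy)-3-(3-methylbut-2-en-1-yl)benzamide | CCN(CC)C(=O)c1c(O)cc(OCOC)c(CC=C(C)C)c1OCOC | intermediate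
10 | 7-hydroxy-2,2-dimethylchroman-4-one | CC1(C)CC(=O)c2ccc(O)cc2O1 | starting material
11 | 2,2-dimethylchromane-4,7-diol (racemic; formed in the flask) | CC1(C)CC(O)c2ccc(O)cc2O1 | intermediate
12 | 2,2-dimethyl-2H-chromen-7-ol | CC1(C)C=Cc2ccc(O)cc2O1 | intermediate
13 | 7-hydroxy-2,2-dimethyl-2H-chromene-6-carbaldehyde | CC1(C)C=Cc2cc(C=O)c(O)cc2O1 | intermediate
14 | 7-(methoxymethoxy)-2,2-dimethyl-2H-chromene-6-carbaldehyde | CC1(C)C=Cc2cc(C=O)c(OCOC)cc2O1 | intermediate
15 | [7-(methoxymethoxy)-2,2-dimethyl-2H-chromen-6-yl]methanol | CC1(C)C=Cc2cc(CO)c(OCOC)cc2O1 | intermediate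
16 | N,N-diethyl-2,4-bis(methoxymethoxy)-6-{[7-(methoxymethoxy)-2,2-dimethyl-2H-chromen-6-yl]methoxy}-3-(3-methylbut-2-en-1-yl)benzamide | CCN(CC)C(=O)c1c(OCc2cc3c(cc2OCOC)OC(C)(C)C=C3)cc(OCOC)c(CC=C(C)C)c1OCOC | intermediate
17 | lithium 4,6-bis(methoxymethoxy)-2-[7-(methoxymethoxy)-2,2-dimethyl-2H-chromen-6-yl]-5-(3-methylbut-2-en-1-yl)-1-benzofuran-3-olate (formed in the flask) | [Li+].[O-]c1c(-c2cc3c(cc2OCOC)OC(C)(C)C=C3)oc2cc(OCOC)c(CC=C(C)C)c(OCOC)c12 | intermediate
18 | 4,6-bis(methoxymethoxy)-1a-[7-(methoxymethoxy)-2,2-dimethyl-2H-chromen-6-yl]-5-(3-methylbut-2-en-1-yl)-1,1a-dihydro-6bH-cyclopropa[b][1]benzofuran-6b-ol (racemic, cis-fused; one enantiomer drawn) | O[C@@]12C[C@]1(c1cc3c(cc1OCOC)OC(C)(C)C=C3)Oc1cc(OCOC)c(CC=C(C)C)c(OCOC)c12 | intermediate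
19 | 5,7-bis(methoxymethoxy)-2-[7-(methoxymethoxy)-2,2-dimethyl-2H-chromen-6-yl]-6-(3-methylbut-2-en-1-yl)-4H-chromen-4-one | CC(C)=CCc1c(OCOC)cc2oc(-c3cc4c(cc3OCOC)OC(C)(C)C=C4)cc(=O)c2c1OCOC | intermediate
20 | (2S)-5,7-bis(methoxymethoxy)-2-[7-(methoxymethoxy)-2,2-dimethyl-2H-chromen-6-yl]-6-(3-methylbut-2-en-1-yl)-2,3-dihydro-4H-chromen-4-one | CC(C)=CCc1c(OCOC)cc2c(c1OCOC)C(=O)C[C@@H](c1cc3c(cc1OCOC)OC(C)(C)C=C3)O2 | intermediate
21 | (2S)-5,7-dihydroxy-2-(7-hydroxy-2,2-dimethyl-2H-chromen-6-yl)-6-(3-methylbut-2-en-1-yl)-2,3-dihydro-4H-chromen-4-one | CC(C)=CCc1c(O)cc2c(c1O)C(=O)C[C@@H](c1cc3c(cc1O)OC(C)(C)C=C3)O2 | target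

Total steps: 14. Longest linear sequence: 10 steps (steps 1–5 and 10–14, from resorcinol); the ring B branch (steps 6–9) joins at step 10.

**Steps most likely to fail**

Step 12. The alkoxy radical may cleave the external cyclopropane bond, the C2 radical may be intercepted before it is oxidized, or the metal oxidants may attack the chromene and the electron-rich arenes. The fallback runs the same one-carbon ring expansion as a Dowd–Beckwith radical chain. It sets out from 16: LiN(iPr)2 as in step 11 gives enolate 17, which is C-alkylated at C2 with CH2I2 (DMPU, THF) to the iodomethyl ketone F1. Slow addition of Bu3SnH with AIBN in benzene at 80 °C should generate the primary radical, which adds 3-exo-trig to the ketone carbonyl; the cyclopropyloxy radical opens to the ring-expanded C2 radical, and hydrogen transfer gives the racemic flavanone F2. Preparative HPLC on cellulose tris(3,5-dimethylphenylcarbamate) separates the enantiomers, and the (2S) enantiomer is 20, where the route continues with step 14.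

Step 11. The benzylic ether may be deprotonated incompletely or undergo a 1,2-aryl (Wittig-type) shift, the carbenoid may attack oxygen instead of C2, or a stepwise β-metallated ketone may expel the ring phenoxide. A failure confined to the carbenoid stage is covered by the iodide route above. The fallback here gives up the ring expansion and closes ring C directly; it sets out from 6 and 14 and comes back at 19. Seyferth–Gilbert homologation of 14 (dimethyl (1-diazo-2-oxopropyl)phosphonate, K2CO3, MeOH) gives the alkyne F3. Ortho-formylation of 6 (MgCl2, Et3N, (CH2O)n, MeCN) gives the salicylaldehyde F4. F3 is deprotonated with n-BuLi to the lithium acetylide F5, which (2.2 equiv) adds to F4 to give the propargylic alcohol F6. MnO2 in CH2Cl2 oxidizes it to the ynone F7, and DMAP (cat.) in DMF should induce 6-endo addition of the phenol to the ynone to give 19.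

Step 13. Facial selectivity at the hindered C2 (flanked by an ortho-substituted aryl group) may be poor, 1,2-reduction may compete, or the chromene alkene may be hydrocuprated. The fallback replaces the conjugate reduction by transfer hydrogenation with dynamic kinetic resolution; it sets out from 19 and comes back at 20. With RuCl[(S,S)-TsDPEN](p-cymene), HCO2H and DBU in MeCN at 40 °C, conjugate transfer hydrogenation should give 20 together with the (2R) enantiomer F8. The two interconvert under the basic conditions by reversible opening of ring C, while the catalyst reduces the (2S) ketone faster to the (2S,4S)-flavan-4-ol F9 (by analogy with 1-tetralone the (S,S) ligand should give the (4S) carbinol, cis to the aryl group). Dess–Martin periodinane in CH2Cl2 re-oxidizes C4 and returns 20.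

**Further compounds**
F1 | step 12 | 2-(iodomethyl)-4,6-bis(methoxymethoxy)-2-[7-(methoxymethoxy)-2,2-dimethyl-2H-chromen-6-yl]-5-(3-methylbut-2-en-1-yl)-1-benzofuran-3(2H)-one (racemic) | CC(C)=CCc1c(OCOC)cc2OC(CI)(c3cc4c(cc3OCOC)OC(C)(C)C=C4)C(=O)c2c1OCOC
F2 | step 12 | racemic 5,7-bis(methoxymethoxy)-2-[7-(methoxymethoxy)-2,2-dimethyl-2H-chromen-6-yl]-6-(3-methylbut-2-en-1-yl)-2,3-dihydro-4H-chromen-4-one | CC(C)=CCc1c(OCOC)cc2c(c1OCOC)C(=O)CC(c1cc3c(cc1OCOC)OC(C)(C)C=C3)O2
F3 | step 11 | 6-ethynyl-7-(methoxymethoxy)-2,2-dimethyl-2H-chromene | C#Cc1cc2c(cc1OCOC)OC(C)(C)C=C2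
F4 | step 11 | 6-hydroxy-2,4-bis(methoxymethoxy)-3-(3-methylbut-2-en-1-yl)benzaldehyde | O=Cc1c(O)cc(OCOC)c(CC=C(C)C)c1OCOC
F5 | step 11 | lithium [7-(methoxymethoxy)-2,2-dimethyl-2H-chromen-6-yl]acetylide (formed in the flask) | [Li]C#Cc1cc2c(cc1OCOC)OC(C)(C)C=C2
F6 | step 11 | 1-[6-hydroxy-2,4-bis(methoxymethoxy)-3-(3-methylbut-2-en-1-yl)phenyl]-3-[7-(methoxymethoxy)-2,2-dimethyl-2H-chromen-6-yl]prop-2-yn-1-ol (racemic) | OC(C#Cc1cc2c(cc1OCOC)OC(C)(C)C=C2)c1c(O)cc(OCOC)c(CC=C(C)C)c1OCOC
F7 | step 11 | 1-[6-hydroxy-2,4-bis(methoxymethoxy)-3-(3-methylbut-2-en-1-yl)phenyl]-3-[7-(methoxymethoxy)-2,2-dimethyl-2H-chromen-6-yl]prop-2-yn-1-one | O=C(C#Cc1cc2c(cc1OCOC)OC(C)(C)C=C2)c1c(O)cc(OCOC)c(CC=C(C)C)c1OCOC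
F8 | step 13 | (2R)-5,7-bis(methoxymethoxy)-2-[7-(methoxymethoxy)-2,2-dimethyl-2H-chromen-6-yl]-6-(3-methylbut-2-en-1-yl)-2,3-dihydro-4H-chromen-4-one (formed in the flask) | CC(C)=CCc1c(OCOC)cc2c(c1OCOC)C(=O)C[C@H](c1cc3c(cc1OCOC)OC(C)(C)C=C3)O2
F9 | step 13 | (2S,4S)-5,7-bis(methoxymethoxy)-2-[7-(methoxymethoxy)-2,2-dimethyl-2H-chromen-6-yl]-6-(3-methylbut-2-en-1-yl)-3,4-dihydro-2H-chromen-4-ol | CC(C)=CCc1c(OCOC)cc2c(c1OCOC)[C@@H](O)C[C@@H](c1cc3c(cc1OCOC)OC(C)(C)C=C3)O2
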